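Neither D nor X was read in larch or oak, so the product excess cannot be read off these runs; what they do give is S, the sum of Q and E as a percentage of the two charged.

| setting | larch | oak | flask |
|---|---|---|---|
| Q | 10 mM | 15 mM | 10 mM |
| E | 10 mM | 15 mM | 10 mM |
| L | 0.81 mM (held) | 0.81 mM (held) | 0.81 mM (held) |
| G | 0.5 mol% | 0.5 mol% | 0.5 mol% |
| remark | the very flask that is asked about, followed so far | run made earlier |  |
| time |  |  | 25 h |

| run | time / h | Q / % | E / % |
|---|---|---|---|
| larch | 0.200 | 49.1 | 48.5 |
| larch | 0.667 | 46.2 | 47.0 |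
| larch | 1.00 | 42.6 | 45.3 |
| larch | 1.50 | 40.4 | 43.0 |
| larch | 2.50 | 35.1 | 37.2 |
| larch | 3.00 | 33.0 | 36.0 |
| oak | 1.33 | 39.6 | 43.0 |
| oak | 3.00 | 29.1 | 32.7 |
| oak | 6.00 | 16.1 | 19.4 |
| oak | 10.0 | 7.9 | 8.0 |
| oak | 12.0 | 4.6 | 6.4 |
| oak | 20.0 | 0.4 | 1.2 |

(each reading ± 0.5 percentage points)

- G is single-handed; Q and E are mirror images of each other, charged as a racemate, each of them at the stated concentration
- at the start none of J is dissolved
- steps that have been proposed: J + G + Q -> G + D; J + G + E -> G + X; Q <-> E; L <-> J; J <-> Z
- an excess is below zero if the other one leads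

* part of the Q and E charged together that has reacted at 25 h
* excess of D over X in the product at 25 h
* excess of E over Q among what is left of the two at 25 h

I draw S for the flask as one falling exponential with a mean pseudo-first-order constant, ln(charged/left)/time. Oak's last reading, at 20.0 h, has S at 1.60%. Both proposed consuming steps carry G, L is the same, and oak holds more G than larch, so I divide oak's constant by its G and get 2.76 /mM/h. This κ, the mean constant per mM of G, is what I carry.

With 0.0500 mM of G, the flask has a mean constant of 0.138 /h. At 3.00 h this curve stands at 66.1% where larch reads 69.0%, so the larch readings start flatter than the mean curve. On this curve S reaches half of the charge at 5.02 h. At 25 h the curve stands at 3.19%, so I commit to c near 96.8%. Oak's 12.0 h reading, used the same way, leaves 4.66%, more than that; this gap is the error I allow. I give no excess.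

The forecast says c 96% (93% to 98.5%), eS 17% (6% to 35%) and eP 1% (0.3% to 2.5%), by “eP ≈ eS(1−c)/c”.

The flask gives c 97.0%, eP 28.7% and eS 5.20%.

    J + G + Q → G + D (k = 4.96 × 10⁶ /M²/h)
    J + G + E → G + X (k = 2.53 × 10⁶ /M²/h)
    Q ⇌ E (k = 0.467 /h)
    L ⇌ J, rate k4*(csat - [J]) (kL = 18.3 /h)
    J ⇌ Z (K = 3.11, k = 0.0914 /h)

The forecast parts from the flask on the excesses, not on c: at 25.0 h D stands at 62.4% and X at 34.6%, and the relaxation half-life of Q and E by the step Q ⇌ E, both ways together, is 0.742 h, short against that time. For a neighbour flask, like this one but with 0.3 mol% of G, κ gives 0.0827 /h and c of 87.4%. That flask gives c 88.2%, with eS 3.10% and eP 30.0%.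

(The runs are calculated for an exercise; noise was put on by code.)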